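**Retrosynthetic overview**
1. Target 23 ⇐ bis-acetonide 22; the C-6 quaternary methyl is added last, by β-face cyclopropanation and hydrogenolysis of the C6=C7 alkene of trans-decalone 19 (no Robinson annulation, no Wieland–Miescher ketone).
2. Ring A (formed second) ⇐ titanium-induced keto ester cyclization of 17 across C1–C2: the ester carbon becomes the C-2 ketone, the ketone carbon becomes C-1(H).
3. Keto ester 17 ⇐ aldehyde 14 + side-chain Grignard 15 (tertiary carbinol from (R)-2-methylglycidol).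
4. Ring B (formed first) ⇐ catalytic enantioselective Diels–Alder of (E)-enal 13 with diene 10: the (E) geometry becomes the trans ring fusion, the catalyst sets C-4a/C-8a, and the diene carries the secondary carbinol from (R)-glyceraldehyde.

Assumption: ring positions of all intermediates are cited with the decalin numbering of the target (C-1 side chain, C-2 ketone, C-4a/C-8a ring fusion, C-6 diol-bearing carbon); α is the face of the 8a-methyl, β the face of H-4a.

**Step 1**
Reactants: 1 (R)-2-methylglycidol; 2 allylmagnesium chloride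
Product: 3 (S)-2-methylhex-5-ene-1,2-diol
Conditions: 2 (2.5 equiv), CuI (10 mol%), THF, −40 → 0 °C; aq NH4Cl
Reagents that add atoms: none
Why: Copper-catalysed SN2 epoxide opening at the unsubstituted carbon leaves the quaternary centre untouched (the label changes from R to S only through a priority switch), and the cold magnesium alkoxide does not undergo Payne equilibration.

**Step 2**
Reactants: 3 (S)-2-methylhex-5-ene-1,2-diol
Product: 4 (4S)-4-(but-3-en-1-yl)-2,2,4-trimethyl-1,3-dioxolane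
Conditions: 2,2-dimethoxypropane, pyridinium p-toluenesulfonate (cat.), CH2Cl2, rt
Reagents that add atoms: 2,2-dimethoxypropane, COC(C)(C)OC
Why: Acid-catalysed transacetalisation protects the 1,2-diol as its acetonide.

**Step 3**
Reactants: 4 (4S)-4-(but-3-en-1-yl)-2,2,4-trimethyl-1,3-dioxolane
Product: 6 3-[(4S)-2,2,4-trimethyl-1,3-dioxolan-4-yl]propan-1-ol, via secondary ozonide 5 (not isolated)
Conditions: O3, CH2Cl2, −78 °C; then NaBH4, MeOH, −78 °C → rt
Reagents that add atoms: ozone, [O-][O+]=O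
Why: Ozonolysis with reductive (hydride) work-up removes the terminal carbon and gives the primary alcohol; the acetonide is inert.

**Step 4**
Reactants: 6 3-[(4S)-2,2,4-trimethyl-1,3-dioxolan-4-yl]propan-1-ol
Product: 7 (4S)-4-(3-bromopropyl)-2,2,4-trimethyl-1,3-dioxolane
Conditions: CBr4, PPh3, CH2Cl2, 0 °C
Reagents that add atoms: carbon tetrabromide, BrC(Br)(Br)Br
Why: Appel bromination converts the primary alcohol under neutral conditions that keep the acetonide.

**Step 5**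
Reactants: 8 (R)-2,2-dimethyl-1,3-dioxolane-4-carbaldehyde
Product: 9 (4S)-4-ethynyl-2,2-dimethyl-1,3-dioxolane
Conditions: dimethyl (1-diazo-2-oxopropyl)phosphonate, K2CO3, MeOH, 0 °C → rt
Reagents that add atoms: dimethyl (1-diazo-2-oxopropyl)phosphonate, CC(=O)C(=[N+]=[N-])P(=O)(OC)OC
Why: Seyferth–Gilbert homologation (Ohira–Bestmann variant) under mild base keeps the α-alkoxy stereocentre (R becomes S by priority switch only).

**Step 6**
Reactants: 9 (4S)-4-ethynyl-2,2-dimethyl-1,3-dioxolane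
Product: 10 (4S)-4-(buta-1,3-dien-2-yl)-2,2-dimethyl-1,3-dioxolane
Conditions: ethylene (1 atm), second-generation Grubbs catalyst RuCl2(=CHPh)(PCy3)(1,3-dimesitylimidazolidin-2-ylidene) (5 mol%), CH2Cl2, rt
Reagents that add atoms: ethylene, C=C
Why: Ruthenium-catalysed enyne cross-metathesis of a terminal alkyne with ethylene gives the 2-substituted buta-1,3-diene.

**Step 7**
Reactants: 11 methyl 4-oxobutanoate; 12 2-(triphenylphosphoranylidene)propanal
Product: 13 methyl (4E)-5-methyl-6-oxohex-4-enoate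
Conditions: toluene, 90 °C
Reagents that add atoms: none
Why: Wittig olefination with a formyl-stabilised ylide gives the (E)-2-methyl-2-enal selectively.

**Step 8**
Reactants: 10 (4S)-4-(buta-1,3-dien-2-yl)-2,2-dimethyl-1,3-dioxolane; 13 methyl (4E)-5-methyl-6-oxohex-4-enoate
Product: 14 methyl 3-[(1S,6S)-3-[(4S)-2,2-dimethyl-1,3-dioxolan-4-yl]-6-formyl-6-methylcyclohex-3-en-1-yl]propanoate
Conditions: (R)-1-(2-methylphenyl)-3,3-diphenyltetrahydro-1H,3H-pyrrolo[1,2-c][1,3,2]oxazaborole (20 mol%), HN(SO2CF3)2 (20 mol%), CH2Cl2, −78 → −20 °C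
Reagents that add atoms: none
Why: Catalytic enantioselective Diels–Alder reaction (cationic oxazaborolidine, Corey type): by the formyl C–H···O model the (R)-catalyst should expose the Cα-Si face of the s-trans enal (to be confirmed on the adduct; the (S)-catalyst gives the ring diastereomer), the 2-substituted diene adds "para", and the (E) geometry of 13 is carried suprafacially into the trans C-4a H / C-8a CH3 relationship.

**Step 9**
Reactants: 7 (4S)-4-(3-bromopropyl)-2,2,4-trimethyl-1,3-dioxolane; 14 methyl 3-[(1S,6S)-3-[(4S)-2,2-dimethyl-1,3-dioxolan-4-yl]-6-formyl-6-methylcyclohex-3-en-1-yl]propanoate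
Product: 16 methyl 3-[(1S,6S)-3-[(4S)-2,2-dimethyl-1,3-dioxolan-4-yl]-6-{1-hydroxy-4-[(4S)-2,2,4-trimethyl-1,3-dioxolan-4-yl]butyl}-6-methylcyclohex-3-en-1-yl]propanoate (both carbinol epimers), via Grignard reagent 15 (not isolated)
Conditions: 7, Mg, THF, rt; then 14, THF, −78 °C; aq NH4Cl
Reagents that add atoms: none
Why: Grignard addition to the aldehyde, which reacts far faster than the methyl ester at −78 °C; the new carbinol centre is oxidised in the next step.

**Step 10**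
Reactants: 16 (hydroxy ester, both carbinol epimers)
Product: 17 methyl 3-[(1S,6S)-3-[(4S)-2,2-dimethyl-1,3-dioxolan-4-yl]-6-methyl-6-{4-[(4S)-2,2,4-trimethyl-1,3-dioxolan-4-yl]butanoyl}cyclohex-3-en-1-yl]propanoate
Conditions: NPr4RuO4 (5 mol%), N-methylmorpholine N-oxide, 4 Å MS, CH2Cl2, rt
Reagents that add atoms: none
Why: Ley–Griffith oxidation of the secondary alcohol gives the ketone; acetonides, ester and alkene are untouched.

**Step 11**
Reactants: 17 (keto ester)
Product: 19 (1R,4aS,8aS)-6-[(4S)-2,2-dimethyl-1,3-dioxolan-4-yl]-8a-methyl-1-{3-[(4S)-2,2,4-trimethyl-1,3-dioxolan-4-yl]propyl}-3,4,4a,5,8,8a-hexahydronaphthalen-2(1H)-one, via methyl enol ether 18 (not isolated)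
Conditions: TiCl3(dimethoxyethane)1.5, Zn(Cu), dimethoxyethane, reflux, 17 added over 30 h; then oxalic acid, wet SiO2, CH2Cl2, rt; then K2CO3 (cat.), MeOH, rt
Reagents that add atoms: water, O
Why: Titanium-induced keto ester cyclization (McMurry–Miller) couples the ketyl of the C-1 ketone with the ester carbonyl to give enol ether 18, whose hydrolysis makes the former ester carbon the C-2 ketone and C-1 a CH; equilibration places the C-1 chain equatorial (1R).

**Step 12**
Reactants: 19 (decalone with C6=C7 alkene)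
Product: 20 (1R,4aS,6R,7S,8aS)-6-[(4S)-2,2-dimethyl-1,3-dioxolan-4-yl]-8a-methyl-6,7-methano-1-{3-[(4S)-2,2,4-trimethyl-1,3-dioxolan-4-yl]propyl}octahydronaphthalen-2(1H)-one (cyclopropane CH2 on the β-face)
Conditions: Et2Zn, CF3CO2H, CH2I2, CH2Cl2, 0 °C → rt
Reagents that add atoms: diiodomethane, ICI
Why: Simmons–Smith cyclopropanation (Shi's CF3CO2ZnCH2I): in the rigid trans-decalin the axial 8a-methyl shields the α-face at C-7, as the angular methyl does in Δ2-steroids, so CH2 is delivered to the β-face of C6=C7.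

**Step 13**
Reactants: 20 (cyclopropane)
Product: 21 (1R,4aS,6S,8aS)-6-[(4S)-2,2-dimethyl-1,3-dioxolan-4-yl]-6,8a-dimethyl-1-{3-[(4S)-2,2,4-trimethyl-1,3-dioxolan-4-yl]propyl}decahydronaphthalen-2-ol (C-2 epimers)
Conditions: H2 (4 atm), PtO2, AcOH, rt
Reagents that add atoms: none
Why: Catalytic hydrogenolysis cleaves the least hindered cyclopropane bond (C7–CH2), leaving the added carbon as the axial β-methyl of the 6S quaternary centre with the dioxolane equatorial; the C-2 ketone is reduced in the same operation and the acetonides survive anhydrous AcOH.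

**Step 14**
Reactants: 21 (alcohol, C-2 epimers)
Product: 22 (1R,4aS,6S,8aS)-6-[(4S)-2,2-dimethyl-1,3-dioxolan-4-yl]-6,8a-dimethyl-1-{3-[(4S)-2,2,4-trimethyl-1,3-dioxolan-4-yl]propyl}octahydronaphthalen-2(1H)-one
Conditions: NPr4RuO4 (5 mol%), N-methylmorpholine N-oxide, 4 Å MS, CH2Cl2, rt
Reagents that add atoms: none
Why: Ley–Griffith oxidation converts both C-2 epimers back into the single ketone.

**Step 15**
Reactants: 22 (bis-acetonide ketone)
Product: 23 (1R,4aS,6S,8aS)-6-[(1S)-1,2-dihydroxyethyl]-1-[(4S)-4,5-dihydroxy-4-methylpentyl]-6,8a-dimethyloctahydronaphthalen-2(1H)-one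
Conditions: 1 M HCl, THF, rt
Reagents that add atoms: none
Why: Acid-catalysed acetal hydrolysis frees both diols, and C-1 stays in its thermodynamically preferred equatorial (1R) configuration.

**Compound list**
1 | (R)-2-methylglycidol, [(2R)-2-methyloxiran-2-yl]methanol | C[C@@]1(CO)CO1 | starting material
2 | allylmagnesium chloride | C=CC[Mg]Cl | starting material
3 | (S)-2-methylhex-5-ene-1,2-diol | C[C@@](O)(CO)CCC=C | intermediate
4 | (4S)-4-(but-3-en-1-yl)-2,2,4-trimethyl-1,3-dioxolane | CC1(C)OC[C@](C)(CCC=C)O1 | intermediate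
5 | 3-{2-[(4S)-2,2,4-trimethyl-1,3-dioxolan-4-yl]ethyl}-1,2,4-trioxolane (secondary ozonide, not isolated) | CC1(C)OC[C@](C)(CCC2OCOO2)O1 | intermediate
6 | 3-[(4S)-2,2,4-trimethyl-1,3-dioxolan-4-yl]propan-1-ol | CC1(C)OC[C@](C)(CCCO)O1 | intermediate
7 | (4S)-4-(3-bromopropyl)-2,2,4-trimethyl-1,3-dioxolane | CC1(C)OC[C@](C)(CCCBr)O1 | intermediate
8 | (R)-2,2-dimethyl-1,3-dioxolane-4-carbaldehyde ((R)-glyceraldehyde acetonide) | CC1(C)OC[C@H](C=O)O1 | starting material
9 | (4S)-4-ethynyl-2,2-dimethyl-1,3-dioxolane | CC1(C)OC[C@H](C#C)O1 | intermediate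
10 | (4S)-4-(buta-1,3-dien-2-yl)-2,2-dimethyl-1,3-dioxolane | CC1(C)OC[C@H](C(=C)C=C)O1 | intermediate
11 | methyl 4-oxobutanoate | COC(=O)CCC=O | starting material
12 | 2-(triphenylphosphoranylidene)propanal | CC(C=O)=P(c1ccccc1)(c1ccccc1)c1ccccc1 | starting material
13 | methyl (4E)-5-methyl-6-oxohex-4-enoate | COC(=O)CC/C=C(\C)C=O | intermediate
14 | methyl 3-[(1S,6S)-3-[(4S)-2,2-dimethyl-1,3-dioxolan-4-yl]-6-formyl-6-methylcyclohex-3-en-1-yl]propanoate (formyl and propanoate arm trans) | COC(=O)CC[C@H]1CC(=CC[C@]1(C)C=O)[C@H]2COC(C)(C)O2 | intermediate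
15 | {3-[(4S)-2,2,4-trimethyl-1,3-dioxolan-4-yl]propyl}magnesium bromide (not isolated) | CC1(C)OC[C@](C)(CCC[Mg]Br)O1 | intermediate
16 | methyl 3-[(1S,6S)-3-[(4S)-2,2-dimethyl-1,3-dioxolan-4-yl]-6-{1-hydroxy-4-[(4S)-2,2,4-trimethyl-1,3-dioxolan-4-yl]butyl}-6-methylcyclohex-3-en-1-yl]propanoate (both carbinol epimers) | COC(=O)CC[C@H]1CC(=CC[C@]1(C)C(O)CCC[C@@]2(C)COC(C)(C)O2)[C@H]3COC(C)(C)O3 | intermediate
17 | methyl 3-[(1S,6S)-3-[(4S)-2,2-dimethyl-1,3-dioxolan-4-yl]-6-methyl-6-{4-[(4S)-2,2,4-trimethyl-1,3-dioxolan-4-yl]butanoyl}cyclohex-3-en-1-yl]propanoate | COC(=O)CC[C@H]1CC(=CC[C@]1(C)C(=O)CCC[C@@]2(C)COC(C)(C)O2)[C@H]3COC(C)(C)O3 | intermediate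
18 | (4aS,8aS)-6-[(4S)-2,2-dimethyl-1,3-dioxolan-4-yl]-2-methoxy-8a-methyl-1-{3-[(4S)-2,2,4-trimethyl-1,3-dioxolan-4-yl]propyl}-3,4,4a,5,8,8a-hexahydronaphthalene (not isolated) | CC1(C)OC[C@](C)(CCCC2=C(OC)CC[C@H]3CC(=CC[C@@]32C)[C@H]4COC(C)(C)O4)O1 | intermediate
19 | (1R,4aS,8aS)-6-[(4S)-2,2-dimethyl-1,3-dioxolan-4-yl]-8a-methyl-1-{3-[(4S)-2,2,4-trimethyl-1,3-dioxolan-4-yl]propyl}-3,4,4a,5,8,8a-hexahydronaphthalen-2(1H)-one (trans-fused) | CC1(C)OC[C@](C)(CCC[C@H]2C(=O)CC[C@H]3CC(=CC[C@@]32C)[C@H]4COC(C)(C)O4)O1 | intermediate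
20 | (1R,4aS,6R,7S,8aS)-6-[(4S)-2,2-dimethyl-1,3-dioxolan-4-yl]-8a-methyl-6,7-methano-1-{3-[(4S)-2,2,4-trimethyl-1,3-dioxolan-4-yl]propyl}octahydronaphthalen-2(1H)-one (cyclopropane CH2 β, anti to the 8a-methyl) | CC1(C)OC[C@](C)(CCC[C@H]2C(=O)CC[C@H]3C[C@@]4(C[C@@H]4C[C@@]32C)[C@H]5COC(C)(C)O5)O1 | intermediate
21 | (1R,4aS,6S,8aS)-6-[(4S)-2,2-dimethyl-1,3-dioxolan-4-yl]-6,8a-dimethyl-1-{3-[(4S)-2,2,4-trimethyl-1,3-dioxolan-4-yl]propyl}decahydronaphthalen-2-ol (C-2 epimers) | CC1(C)OC[C@](C)(CCC[C@H]2C(O)CC[C@H]3C[C@@](C)([C@H]4COC(C)(C)O4)CC[C@@]32C)O1 | intermediate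
22 | (1R,4aS,6S,8aS)-6-[(4S)-2,2-dimethyl-1,3-dioxolan-4-yl]-6,8a-dimethyl-1-{3-[(4S)-2,2,4-trimethyl-1,3-dioxolan-4-yl]propyl}octahydronaphthalen-2(1H)-one | CC1(C)OC[C@](C)(CCC[C@H]2C(=O)CC[C@H]3C[C@@](C)([C@H]4COC(C)(C)O4)CC[C@@]32C)O1 | intermediate
23 | (1R,4aS,6S,8aS)-6-[(1S)-1,2-dihydroxyethyl]-1-[(4S)-4,5-dihydroxy-4-methylpentyl]-6,8a-dimethyloctahydronaphthalen-2(1H)-one (CNP0153053.1) | C[C@@](O)(CO)CCC[C@H]1C(=O)CC[C@H]2C[C@@](C)([C@H](O)CO)CC[C@@]21C | target

**Step count**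
Total: 15 steps. Longest linear sequence: 11 steps (steps 1–4, then 9–15).

**Steps most likely to fail**

Step 8 (Diels–Alder). The trisubstituted enal may react sluggishly with an allylically oxygenated diene, and the cationic boron catalyst may bind or cleave the acetonide. The fallback sets out from 10 and 13 and comes back at 14. It gives up catalyst control and uses the stereocentre already in 10 as a resolving handle: the cycloaddition is run with the achiral Lewis acid Me2AlCl in CH2Cl2 at −40 °C (or neat at 12 kbar). Because the dioxolane centre is fixed, the two facial modes give 14 and its ring diastereomer, methyl 3-[(1R,6R)-3-[(4S)-2,2-dimethyl-1,3-dioxolan-4-yl]-6-formyl-6-methylcyclohex-3-en-1-yl]propanoate F1. These are separated by preparative HPLC and 14 is carried on.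

Step 11 (keto ester cyclization). The neopentyl ketone may be reduced or couple intermolecularly, and low-valent titanium may attack the allylic acetal. The fallback sets out from 16 and comes back at 19. It replaces the reductive carbonyl–ester coupling by a pinacol closure followed by deoxygenation:
- LiAlH4 (THF, 0 °C) reduces the ester of 16 to the diol 3-[(1S,6S)-3-[(4S)-2,2-dimethyl-1,3-dioxolan-4-yl]-6-{1-hydroxy-4-[(4S)-2,2,4-trimethyl-1,3-dioxolan-4-yl]butyl}-6-methylcyclohex-3-en-1-yl]propan-1-ol F2.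
- Swern oxidation gives the keto aldehyde 3-[(1S,6S)-3-[(4S)-2,2-dimethyl-1,3-dioxolan-4-yl]-6-methyl-6-{4-[(4S)-2,2,4-trimethyl-1,3-dioxolan-4-yl]butanoyl}cyclohex-3-en-1-yl]propanal F3.
- SmI2 (THF, t-BuOH) closes ring A by intramolecular pinacol coupling to the cis-1,2-diol F4.
- Dess–Martin periodinane oxidises only the secondary hydroxyl, giving the 1-hydroxy-2-ketone F5.
- SmI2 in THF/MeOH cleaves the tertiary α-hydroxyl, and K2CO3/MeOH equilibration gives 19.

Step 12 (cyclopropanation, with the hydrogenolysis that follows). The allylic dioxolane oxygens may steer the zinc carbenoid to the wrong face, or the hydrogenolysis may open another cyclopropane bond. The fallback sets out from 19 and comes back at 22, and also removes the reduction and re-oxidation of the ketone. It is a Markovnikov radical hydromethylation by metal-hydride hydrogen-atom transfer. Fe(acac)3, PhSiH3 and preformed formaldehyde N-(octylsulfonyl)hydrazone in THF/MeOH turn the C6=C7 alkene into the tertiary C-6 radical. This radical should add to the hydrazone from the axial β-face (dioxolane staying equatorial) to give the alkyl sulfonyl hydrazide F6, which is not isolated. Warming in MeOH (60 °C) expels the sulfinic acid and nitrogen and leaves the axial C-6 methyl of 22.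

**Further compounds**
F1 | step 8 | methyl 3-[(1R,6R)-3-[(4S)-2,2-dimethyl-1,3-dioxolan-4-yl]-6-formyl-6-methylcyclohex-3-en-1-yl]propanoate | COC(=O)CC[C@@H]1CC(=CC[C@@]1(C)C=O)[C@H]2COC(C)(C)O2
F2 | step 11 | 3-[(1S,6S)-3-[(4S)-2,2-dimethyl-1,3-dioxolan-4-yl]-6-{1-hydroxy-4-[(4S)-2,2,4-trimethyl-1,3-dioxolan-4-yl]butyl}-6-methylcyclohex-3-en-1-yl]propan-1-ol (carbinol epimers) | OCCC[C@H]1CC(=CC[C@]1(C)C(O)CCC[C@@]2(C)COC(C)(C)O2)[C@H]3COC(C)(C)O3
F3 | step 11 | 3-[(1S,6S)-3-[(4S)-2,2-dimethyl-1,3-dioxolan-4-yl]-6-methyl-6-{4-[(4S)-2,2,4-trimethyl-1,3-dioxolan-4-yl]butanoyl}cyclohex-3-en-1-yl]propanal | O=CCC[C@H]1CC(=CC[C@]1(C)C(=O)CCC[C@@]2(C)COC(C)(C)O2)[C@H]3COC(C)(C)O3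
F4 | step 11 | (4aS,8aS)-6-[(4S)-2,2-dimethyl-1,3-dioxolan-4-yl]-8a-methyl-1-{3-[(4S)-2,2,4-trimethyl-1,3-dioxolan-4-yl]propyl}-1,2,3,4,4a,5,8,8a-octahydronaphthalene-1,2-diol (cis-diol) | CC1(C)OC[C@](C)(CCCC2(O)C(O)CC[C@H]3CC(=CC[C@@]32C)[C@H]4COC(C)(C)O4)O1
F5 | step 11 | (4aS,8aS)-6-[(4S)-2,2-dimethyl-1,3-dioxolan-4-yl]-1-hydroxy-8a-methyl-1-{3-[(4S)-2,2,4-trimethyl-1,3-dioxolan-4-yl]propyl}-3,4,4a,5,8,8a-hexahydronaphthalen-2(1H)-one | CC1(C)OC[C@](C)(CCCC2(O)C(=O)CC[C@H]3CC(=CC[C@@]32C)[C@H]4COC(C)(C)O4)O1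
F6 | step 12 | N′-{[(1R,4aS,8aS)-6-[(4S)-2,2-dimethyl-1,3-dioxolan-4-yl]-8a-methyl-2-oxo-1-{3-[(4S)-2,2,4-trimethyl-1,3-dioxolan-4-yl]propyl}decahydronaphthalen-6-yl]methyl}octane-1-sulfonohydrazide (CH2N on the β-face of C-6, target numbering) | CC1(C)OC[C@](C)(CCC[C@H]2C(=O)CC[C@H]3C[C@@](CNNS(=O)(=O)CCCCCCCC)([C@H]4COC(C)(C)O4)CC[C@@]32C)O1
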